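**Plan**

1. Numbering: pinane C1–C7 (C1, C5 bridgeheads; C2 spiro; C6 = CMe2 bridge; C7 = CH2 bridge); ring B = C2, C8, C9, C10 (CH–iPr), C11; ring A = C11, C12 (C=O), C13 (C–Me), C14 (C–OMe), C15 (CMe2), C16 (C=O).
2. Cuts: ring A at C12–C13 and C15–C16 (Claisen/Dieckmann onto a lactone ester); ring B at C10–C11 (radical closure) and C2–C8 (conjugate addition), C2=C11 by Knoevenagel from the pinan-2-one; the pinane at C3–C4 and C5–C6 in one operation.
3. Enabling feature: the cyclobutane C1–C6–C5–C7 and the six-membered ring C1–C2–C3–C4–C5–C7 share C5, and the CH2 bridge C7 can be a carbonyl. A vinyl group C4=C5 on the silyloxy carbon C7 of a cyclopropane C1–C6–C7 therefore lets one cation at C3 bond to C4 and draw C6 from C7 to C5.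
4. Forward: silyloxydiene → cyclopropane → acetal-triggered Prins/semipinacol cascade (both pinane rings) → removal of the helper C7 ketone and C3 methoxy, C2 ketone → quaternary C2 → ring B with lactone → ring A → alkoxy transposition → hydrogenation.
5. Stereochemistry: C1 (and with it C5) from the catalyst-controlled cyclopropanation; C2 from attack anti to the CMe2 bridge; C10 from the 5-exo cyclization on the face away from the C1 bridgehead; C11 from the cis-fused lactone, which also fixes the site of the methoxy group.

Key step: step 6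

Remark: the carbinol carbon C2 and the methoxy-bearing C3 in 7–12, the enolizable C13 in 21 and 22 and the enolizable ring carbon of F1 are not controlled and are erased later, so they are left undefined in the SMILES.

Step 1
Reactants: 1 4-methylpent-1-en-3-one
Product: 2 tert-butyldimethyl[(4-methylpenta-1,3-dien-3-yl)oxy]silane
Conditions: TBSOTf, Et3N, CH2Cl2, 0 °C
Reagents that add atoms: tert-butyldimethylsilyl trifluoromethanesulfonate, CC(C)(C)[Si](C)(C)OS(=O)(=O)C(F)(F)F
Why: Soft enolization (silyl enol ether formation) can only remove the isopropyl methine proton, so the 2-silyloxy diene should form as a single regioisomer.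

Step 2
Reactants: 3 1,1-dimethoxypropan-2-one
Product: 5 1-diazo-3,3-dimethoxypropan-2-one, via 1,1,1-trifluoro-5,5-dimethoxypentane-2,4-dione 4 (not isolated)
Conditions: LiN(SiMe3)2, THF, −78 °C; CF3CO2CH2CF3; then MeSO2N3, Et3N, H2O, MeCN, 25 °C
Reagents that add atoms: methanesulfonyl azide, CS(=O)(=O)N=[N+]=[N-]
Why: Detrifluoroacetylative Regitz diazo transfer: kinetic trifluoroacetylation of the methyl group activates it for diazo transfer, and the trifluoroacetyl group leaves with the sulfonamide.

Step 3
Reactants: 2 tert-butyldimethyl[(4-methylpenta-1,3-dien-3-yl)oxy]silane, 5 1-diazo-3,3-dimethoxypropan-2-one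
Product: 6 1-[(1R,3S)-3-[(tert-butyldimethylsilyl)oxy]-3-ethenyl-2,2-dimethylcyclopropyl]-2,2-dimethoxyethan-1-one (acyl cis to ethenyl)
Conditions: [Ru(NCMe)4(C15H12NO)]PF6 (3 mol %; C15H12NO = cyclometallated 2,4-diphenyl-4,5-dihydrooxazole, the ligand enantiomer that leads to 6), CH2Cl2, 0 °C, slow addition of 5 to excess 2
Reagents that add atoms: none
Why: Metal-carbene cyclopropanation of a silyl enol ether: the electrophilic carbene should add to the most electron-rich double bond of the diene (the tetrasubstituted enol ether), and the chiral catalyst should set both ring stereocentres with the acyl group trans to the bulky silyloxy group and so cis to the vinyl group, as step 6 requires.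

Step 4
Reactants: 6 1-[(1R,3S)-3-[(tert-butyldimethylsilyl)oxy]-3-ethenyl-2,2-dimethylcyclopropyl]-2,2-dimethoxyethan-1-one
Product: 7 1-[(1S,3S)-3-[(tert-butyldimethylsilyl)oxy]-3-ethenyl-2,2-dimethylcyclopropyl]-2,2-dimethoxyethan-1-ol (both carbinol epimers)
Conditions: NaBH4, MeOH, 0 °C
Reagents that add atoms: none
Why: Borohydride reduction of the ketone removes the acceptor from the donor–acceptor cyclopropane; the new carbinol centre forms as a mixture that is erased in step 8.

Step 5
Reactants: 7 1-[(1S,3S)-3-[(tert-butyldimethylsilyl)oxy]-3-ethenyl-2,2-dimethylcyclopropyl]-2,2-dimethoxyethan-1-ol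
Product: 8 tert-butyl{1-[(1S,3S)-3-[(tert-butyldimethylsilyl)oxy]-3-ethenyl-2,2-dimethylcyclopropyl]-2,2-dimethoxyethoxy}dimethylsilane
Conditions: TBSCl, imidazole, DMF, 25–40 °C
Reagents that add atoms: tert-butyldimethylsilyl chloride, CC(C)(C)[Si](C)(C)Cl
Why: Silylation with the silyl chloride (no Lewis acid that could ionize the acetal early) masks the alcohol as an ether that does not interfere with the cationic cascade.

Step 6
Reactants: 8 tert-butyl{1-[(1S,3S)-3-[(tert-butyldimethylsilyl)oxy]-3-ethenyl-2,2-dimethylcyclopropyl]-2,2-dimethoxyethoxy}dimethylsilane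
Product: 9 (1S,5S)-2-[(tert-butyldimethylsilyl)oxy]-3-methoxy-6,6-dimethylbicyclo[3.1.1]heptan-7-one (C2 and C3 epimers)
Conditions: Me3SiOTf (0.2 equiv), 2,6-di-tert-butyl-4-methylpyridine (0.3 equiv), CH2Cl2, −78 °C
Reagents that add atoms: none
Why: Proposed new method: Me3SiOTf ionizes the dimethyl acetal to the oxocarbenium ion at C3; the terminal vinyl carbon C4 adds to it in a 6-endo-trig cation–olefin cyclization (bond C3–C4, ring C1–C2–C3–C4–C5–C7), and the cyclopropylcarbinyl cation at C5 is quenched by a 1,2-shift of the CMe2 carbon C6 from the silyloxy-bearing C7 to C5 (bond C5–C6), which expands the cyclopropane C1–C6–C7 to the cyclobutanone C1–C6–C5–C7 with loss of the silyl group as TBSOMe. The closest known reaction type is the Lewis-acid coupling of acetals with 1-alkenylcyclopropyl silyl ethers to 2-substituted cyclobutanones (Prins addition/semipinacol ring expansion, as in Prins–pinacol cascades), known between two molecules but not with a tether through a cyclopropane carbon that makes the product a bridged bicycle. C1 is carried over from 8 and fixes C5, because the new six-membered ring must be cis-fused to the cyclopropane and C6 migrates on the face it already occupies; C2 and C3 are not controlled and are erased in steps 8 and 9. The step needs migration of the exocyclic cyclopropane bond C7–C6 (bridged [3.1.1] ketone) and not of the ring-fusion bond C7–C1 (fused [3.2.0] ketone): in the bicyclo[4.1.0]heptyl cation C7–C6 lies nearly parallel to the empty p orbital at C5 while C7–C1 lies near its nodal plane, and C6 is the more substituted, better migrating carbon. The saturated C2 keeps the substrate from being a cis-divinylcyclopropane (no Cope rearrangement) and keeps positive charge off the carbon next to C1, which would fragment the donor-substituted cyclopropane.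

Step 7
Reactants: 9 (1S,5S)-2-[(tert-butyldimethylsilyl)oxy]-3-methoxy-6,6-dimethylbicyclo[3.1.1]heptan-7-one
Product: 11 (1S,5S)-3-methoxy-6,6-dimethylbicyclo[3.1.1]heptan-2-ol (C2 and C3 epimers), via hydrazone 10 (not isolated)
Conditions: N2H4·H2O, diethylene glycol, 120 °C; then KOH, 200 °C
Reagents that add atoms: none
Why: Wolff–Kishner reduction deletes the helper carbonyl at C7 (the strained cyclobutanone forms its hydrazone readily and neither bridgehead α-carbon can enolize), and the hot alkaline glycol should also cleave the secondary silyl ether.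

Step 8
Reactants: 11 (1S,5S)-3-methoxy-6,6-dimethylbicyclo[3.1.1]heptan-2-ol
Product: 12 (1S,5S)-3-methoxy-6,6-dimethylbicyclo[3.1.1]heptan-2-one (C3 epimers)
Conditions: Dess–Martin periodinane, NaHCO3, CH2Cl2, 25 °C
Reagents that add atoms: none
Why: Dess–Martin oxidation of the secondary alcohol gives the C2 ketone and erases the C2 stereocentre.

Step 9
Reactants: 12 (1S,5S)-3-methoxy-6,6-dimethylbicyclo[3.1.1]heptan-2-one
Product: 13 (1S,5R)-6,6-dimethylbicyclo[3.1.1]heptan-2-one (nopinone, this enantiomer)
Conditions: SmI2, THF/MeOH, −78 °C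
Reagents that add atoms: none
Why: SmI2 reductive cleavage of an α-alkoxy ketone (enolate formation with loss of methoxide) removes the helper oxygen at C3.

Step 10
Reactants: 13 (1S,5R)-6,6-dimethylbicyclo[3.1.1]heptan-2-one, 14 dimethyl malonate
Product: 15 dimethyl 2-[(1S,5R)-6,6-dimethylbicyclo[3.1.1]heptan-2-ylidene]propanedioate
Conditions: TiCl4, pyridine, THF, 0 → 25 °C
Reagents that add atoms: none
Why: TiCl4/pyridine Knoevenagel condensation of the ketone with the malonate should give the tetrasubstituted alkylidene malonate, which makes C2 electrophilic and installs C11.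

Step 11
Reactants: 15 dimethyl 2-[(1S,5R)-6,6-dimethylbicyclo[3.1.1]heptan-2-ylidene]propanedioate, 16 5-bromo-2-methylpent-2-ene
Product: 18 dimethyl 2-[(1S,2S,5R)-6,6-dimethyl-2-(4-methylpent-3-en-1-yl)bicyclo[3.1.1]heptan-2-yl]propanedioate, via 4-methylpent-3-en-1-ylmagnesium bromide 17 (not isolated)
Conditions: Mg, THF (16 to 17); then 15, CuI (10 mol %), THF, −30 → 0 °C; NH4Cl (aq)
Reagents that add atoms: none
Why: Copper-catalysed conjugate addition of the Grignard reagent to the alkylidene malonate makes the quaternary C2; the reagent should come in anti to the CMe2 bridge (from the side of the CH2 bridge C7), so that C8 ends up anti and the malonate carbon C11 syn to C6.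

Step 12
Reactants: 18 dimethyl 2-[(1S,2S,5R)-6,6-dimethyl-2-(4-methylpent-3-en-1-yl)bicyclo[3.1.1]heptan-2-yl]propanedioate
Product: 19 methyl 3,3,6',6'-tetramethyl-1-oxotetrahydro-1H-spiro[cyclopenta[c]furan-6,2'-bicyclo[3.1.1]heptane]-6a-carboxylate (γ-lactone cis-fused to ring B across C10–C11, on the ring B face of pinane C3; C8 anti to the CMe2 bridge)
Conditions: Mn(OAc)3·2H2O (2.2 equiv), AcOH, 70 °C
Reagents that add atoms: none
Why: Mn(OAc)3-mediated oxidative free-radical cyclization: the malonyl radical at C11 closes ring B by 5-exo-trig addition to the trisubstituted alkene, and the tertiary radical is oxidized to the cation and trapped by the cis ester as the γ-lactone; the side arm at C10 should take the ring face away from the C1 bridgehead and its CMe2 bridge, and the lactone marks the ester cis to that arm as the future C12.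

Step 13
Reactants: 19 lactone ester (as in step 12), 20 2-methylpentan-3-one
Product: 23 cyclic enol ether (ring A closed; oxygen of the C10 side arm bonded to C12; C12=C13, C14=O, C16=O), via hydroxy diketo ester 21 (not isolated), via hydroxy triketone 22 (not isolated)
Conditions: LiN(iPr)2, THF, −78 °C, 20 then 19; further LiN(iPr)2, −78 → 25 °C; 1 M HCl; TsOH (cat.), toluene, 60 °C
Reagents that add atoms: none
Why: Crossed Claisen then Dieckmann-type condensation: the kinetic enolate of the ethyl ketone should attack the lactone carbonyl (more electrophilic and on the less shielded face) with release of the tertiary alkoxide, the γ-carbanion of the resulting β-diketone closes ring A on the methyl ester, and on acid work-up the tertiary alcohol condenses with the neighbouring C12 carbonyl, so C11 keeps the configuration fixed by the lactone.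

Step 14
Reactants: 23 cyclic enol ether (as in step 13)
Product: 24 target skeleton with prop-1-en-2-yl in place of isopropyl at C10
Conditions: Me3OBF4, 2,6-di-tert-butyl-4-methylpyridine, CH2Cl2, 0 → 25 °C
Reagents that add atoms: trimethyloxonium tetrafluoroborate, C[O+](C)C.F[B-](F)(F)F
Why: Proposed new method: O-methylation of the vinylogous ester carbonyl (C14=O) gives a 1,3-dialkoxyallyl cation that can only lose the tertiary alkyl group from the ring oxygen on C12 (heterolysis to the tertiary cation, then E1 loss of a methyl proton to the hindered base), so C12 becomes the ketone and C14 the methyl enol ether; the closest known reactions are O-alkylation of 3-alkoxyenones by trialkyloxonium salts to 1,3-dialkoxyallyl cations and acid cleavage of tert-alkyl ethers and esters.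

Step 15
Reactants: 24 C10 prop-1-en-2-yl compound (as in step 14)
Product: 25 CNP0307059.1 (target)
Conditions: H2 (1 atm), Pd/C, EtOAc, 25 °C
Reagents that add atoms: none
Why: Catalytic hydrogenation saturates the 1,1-disubstituted alkene to the isopropyl group without making a stereocentre; the tetrasubstituted enol ether double bond of ring A is too hindered to be reduced.

**Compound list**

1 | 4-methylpent-1-en-3-one | C=CC(=O)C(C)C | starting material
2 | tert-butyldimethyl[(4-methylpenta-1,3-dien-3-yl)oxy]silane | C=CC(O[Si](C)(C)C(C)(C)C)=C(C)C | intermediate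
3 | 1,1-dimethoxypropan-2-one | CC(=O)C(OC)OC | starting material
4 | 1,1,1-trifluoro-5,5-dimethoxypentane-2,4-dione | COC(OC)C(=O)CC(=O)C(F)(F)F | intermediate
5 | 1-diazo-3,3-dimethoxypropan-2-one | COC(OC)C(=O)C=[N+]=[N-] | intermediate
6 | 1-[(1R,3S)-3-[(tert-butyldimethylsilyl)oxy]-3-ethenyl-2,2-dimethylcyclopropyl]-2,2-dimethoxyethan-1-one (acyl cis to ethenyl) | C=C[C@@]1(O[Si](C)(C)C(C)(C)C)C(C)(C)[C@H]1C(=O)C(OC)OC | intermediate
7 | 1-[(1S,3S)-3-[(tert-butyldimethylsilyl)oxy]-3-ethenyl-2,2-dimethylcyclopropyl]-2,2-dimethoxyethan-1-ol (carbinol epimers) | C=C[C@@]1(O[Si](C)(C)C(C)(C)C)C(C)(C)[C@H]1C(O)C(OC)OC | intermediate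
8 | tert-butyl{1-[(1S,3S)-3-[(tert-butyldimethylsilyl)oxy]-3-ethenyl-2,2-dimethylcyclopropyl]-2,2-dimethoxyethoxy}dimethylsilane | C=C[C@@]1(O[Si](C)(C)C(C)(C)C)C(C)(C)[C@H]1C(O[Si](C)(C)C(C)(C)C)C(OC)OC | intermediate
9 | (1S,5S)-2-[(tert-butyldimethylsilyl)oxy]-3-methoxy-6,6-dimethylbicyclo[3.1.1]heptan-7-one (C2, C3 epimers) | CC(C)(C)[Si](C)(C)OC1C(OC)C[C@@H]2C(=O)[C@H]1C2(C)C | intermediate
10 | C7 hydrazone of 9 | CC(C)(C)[Si](C)(C)OC1C(OC)C[C@@H]2C(=NN)[C@H]1C2(C)C | intermediate
11 | (1S,5S)-3-methoxy-6,6-dimethylbicyclo[3.1.1]heptan-2-ol (C2, C3 epimers) | OC1C(OC)C[C@@H]2C[C@H]1C2(C)C | intermediate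
12 | (1S,5S)-3-methoxy-6,6-dimethylbicyclo[3.1.1]heptan-2-one (C3 epimers) | O=C1C(OC)C[C@@H]2C[C@H]1C2(C)C | intermediate
13 | (1S,5R)-6,6-dimethylbicyclo[3.1.1]heptan-2-one | O=C1CC[C@@H]2C[C@H]1C2(C)C | intermediate
14 | dimethyl malonate | COC(=O)CC(=O)OC | starting material
15 | dimethyl 2-[(1S,5R)-6,6-dimethylbicyclo[3.1.1]heptan-2-ylidene]propanedioate | COC(=O)C(C(=O)OC)=C1CC[C@@H]2C[C@H]1C2(C)C | intermediate
16 | 5-bromo-2-methylpent-2-ene | CC(C)=CCCBr | starting material
17 | (4-methylpent-3-en-1-yl)magnesium bromide | CC(C)=CCC[Mg]Br | intermediate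
18 | dimethyl 2-[(1S,2S,5R)-6,6-dimethyl-2-(4-methylpent-3-en-1-yl)bicyclo[3.1.1]heptan-2-yl]propanedioate (malonate carbon syn to the CMe2 bridge) | CC(C)=CCC[C@]1(C(C(=O)OC)C(=O)OC)CC[C@@H]2C[C@H]1C2(C)C | intermediate
19 | methyl 3,3,6',6'-tetramethyl-1-oxotetrahydro-1H-spiro[cyclopenta[c]furan-6,2'-bicyclo[3.1.1]heptane]-6a-carboxylate (lactone cis-fused on the ring B face of pinane C3) | COC(=O)[C@]12C(=O)OC(C)(C)[C@H]1CC[C@@]21CC[C@@H]2C[C@H]1C2(C)C | intermediate
20 | 2-methylpentan-3-one | CCC(=O)C(C)C | starting material
21 | hydroxy diketo ester: ring B with CO2Me and 2,4-dimethyl-3-oxopentanoyl on C11 and 2-hydroxypropan-2-yl on C10 (C13 epimers) | COC(=O)[C@]1(C(=O)C(C)C(=O)C(C)C)[C@@H](C(C)(C)O)CC[C@@]12CC[C@@H]3C[C@H]2C3(C)C | intermediate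
22 | hydroxy triketone: ring A closed (C12, C14, C16 carbonyls, C13 H/Me), 2-hydroxypropan-2-yl on C10 | CC1C(=O)[C@@]2(C(=O)C(C)(C)C1=O)[C@@H](C(C)(C)O)CC[C@@]21CC[C@@H]2C[C@H]1C2(C)C | intermediate
23 | cyclic enol ether: side-arm oxygen on C12, C12=C13, C14=O, C16=O (dihydrofuran fused across C10–C11–C12) | CC1=C2OC(C)(C)[C@H]3CC[C@@]4(CC[C@@H]5C[C@H]4C5(C)C)[C@@]23C(=O)C(C)(C)C1=O | intermediate
24 | target skeleton with prop-1-en-2-yl at C10 | COC1=C(C)C(=O)[C@@]2(C(=O)C1(C)C)[C@@H](C(C)=C)CC[C@@]21CC[C@@H]2C[C@H]1C2(C)C | intermediate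
25 | CNP0307059.1 | COC1=C(C)C(=O)[C@@]2(C(=O)C1(C)C)[C@@H](C(C)C)CC[C@@]21CC[C@@H]2C[C@H]1C2(C)C | target

**Totals**

Total step count: 15. Longest linear sequence: 14 steps (steps 1 and 3–15; step 2 is a one-step side branch that makes 5).

**Steps most likely to fail**

1. Step 6 (key step). What may go wrong: opening of the silyloxycyclopropane by the Lewis acid before the ring closure, or shift of the ring-fusion bond C7–C1 in place of C7–C6, giving the fused instead of the bridged ketone. The fallback uses known reaction types, sets out from 8 and comes back at 9, and makes the two bonds one after the other. Phenylselenenyl chloride (CH2Cl2, −78 °C) should add to the vinyl group and trigger the electrophile-induced ring expansion known for 1-vinylcyclopropanol derivatives, giving the selenide cyclobutanone F1 (bond C5–C6). Oxidation with H2O2 and selenoxide elimination should give the 2-methylidenecyclobutanone F2. Mild hydrolysis of the acetal (pyridinium tosylate, wet acetone) gives the aldehyde F3. SmI2 (THF, t-BuOH, −78 °C) should then close the six-membered ring by reductive aldehyde–enone coupling (ketyl addition to the exocyclic enone, bond C3–C4) to the hydroxy ketone F4. O-Methylation (MeOTf, 2,6-di-tert-butylpyridine) returns to 9.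

2. Step 14. What may go wrong: ionization of the tertiary ether before O-methylation, which would lose the regiocontrol, or elimination of the tertiary cation toward C10, which would erase that stereocentre. The fallback uses known chemistry, sets out from 23 and comes back at 25. Ionic hydrogenolysis (CF3CO2H, Et3SiH, CH2Cl2) should cleave the tertiary alkyl–oxygen bond and reduce the cation to the isopropyl group, giving the free triketone F5. O-Methylation of its enol with Me3SiCHN2 (MeOH/toluene) should favour the C14 oxygen, which is less shielded than the C12 oxygen next to the spiro centre, and gives 25 after separation from the regioisomeric enol ether.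

3. Step 13. What may go wrong: attack of the ketone enolate on the methyl ester in place of the lactone (which would invert the sense of ring A at C11), and slow ring closure at the neopentyl ester. The fallback sets out from 19 and comes back at 21, which is then isolated and closed to 23 under the second half of the step 13 conditions (LiN(iPr)2, then acid). Saponification (LiOH, THF/H2O) and acidification, on which the hydroxy acid relactonizes, give the lactone acid F6, whose carboxylate is inert to enolates. Excess lithium enolate of 20 then can only open the lactone, giving the hydroxy diketo acid F7. One equivalent of Me3SiCHN2 at 0 °C esterifies the acid to 21.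

Further compounds
F1 | step 6 | 2-{1-[(tert-butyldimethylsilyl)oxy]-2,2-dimethoxyethyl}-3,3-dimethyl-4-[(phenylselanyl)methyl]cyclobutan-1-one | COC(OC)C(O[Si](C)(C)C(C)(C)C)[C@H]1C(=O)C(C[Se]c2ccccc2)C1(C)C
F2 | step 6 | 2-{1-[(tert-butyldimethylsilyl)oxy]-2,2-dimethoxyethyl}-3,3-dimethyl-4-methylidenecyclobutan-1-one | COC(OC)C(O[Si](C)(C)C(C)(C)C)[C@H]1C(=O)C(=C)C1(C)C
F3 | step 6 | 2-[(tert-butyldimethylsilyl)oxy]-2-(2,2-dimethyl-3-methylidene-4-oxocyclobutyl)acetaldehyde | O=CC(O[Si](C)(C)C(C)(C)C)[C@H]1C(=O)C(=C)C1(C)C
F4 | step 6 | (1S,5S)-2-[(tert-butyldimethylsilyl)oxy]-3-hydroxy-6,6-dimethylbicyclo[3.1.1]heptan-7-one | CC(C)(C)[Si](C)(C)OC1C(O)C[C@@H]2C(=O)[C@H]1C2(C)C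
F5 | step 14 | free triketone: target with C14=O and C13 H/Me in place of the methyl enol ether | CC1C(=O)[C@@]2(C(=O)C(C)(C)C1=O)[C@@H](C(C)C)CC[C@@]21CC[C@@H]2C[C@H]1C2(C)C
F6 | step 13 | lactone acid: carboxylic acid corresponding to the methyl ester 19 | OC(=O)[C@]12C(=O)OC(C)(C)[C@H]1CC[C@@]21CC[C@@H]2C[C@H]1C2(C)C
F7 | step 13 | hydroxy diketo acid: carboxylic acid corresponding to the methyl ester 21 | OC(=O)[C@]1(C(=O)C(C)C(=O)C(C)C)[C@@H](C(C)(C)O)CC[C@@]12CC[C@@H]3C[C@H]2C3(C)C
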